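**Remarks on the chemistry (assumptions, one line each)**

- Numbering: ring A is C1 (prenyl), C2 (OH), C3 (H), C4 (OH), C5 (CHO), C6 (bonded to the ketone carbon C7); ring B is C1' (bonded to C7), C2' (OH), C3' (H), C4' (CH3), C5' (Cl), C6' (OH).
- Structure check: in the aryne precursor 11 silicon sits on the future C1', the triflate on C2', the MOM ether on C6' and chlorine on C5'; 11 and 24 map atom for atom onto 25, so neither skeleton needed correction.
- The free acid corresponding to 21 is assumed not to be isolable, because a carboxylic acid next to an electron-rich dimethyl acetal should lactonise to a 3-methoxyphthalide by intramolecular acid catalysis; the acid is therefore made and used only as its caesium salt 21.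
- Electrophilic chlorination of a mono-protected orcinol would have to choose among three activated ring positions, so chlorine and methyl are taken from the starting material 1 instead.
- 2-Chloro-3-methylphenol, 3-chloro-3-methylbut-1-yne and 2-(trimethylsilyl)ethanol are taken as commercial; reagents are not numbered.

## Structural features

Pestalone E (25) is a benzophenone in which two pentasubstituted benzene rings are joined only through the ketone carbon C7 (C6–C7–C1'). Ring A carries, in order, a prenyl group (C1), a hydroxyl (C2), hydrogen (C3), a hydroxyl (C4), a formyl group (C5) and the aroyl carbon (C6); ring B carries C7 on C1', hydroxyls on C2' and C6', hydrogen on C3', methyl on C4' and chlorine on C5'. There is no stereocentre, hence no adjacent stereocentres, and the only alkene is the prenyl olefin, whose two methyl groups make it stereochemically silent. The fragile parts are the aldehyde ortho to the diaryl ketone (lactol or lactone formation with neighbouring nucleophiles or base), the prenyl group next to the C2 hydroxyl (acid-induced chroman formation), the electron-rich rings and the aryl chloride (reductive loss). The real difficulty is the C7 ketone, shielded by four ortho substituents (C1 prenyl, C5 formyl, C2' and C6' oxygens), together with placing chlorine next to only one of the two ring B oxygens. The key step uses the fact that C1' lies between two oxygen-bearing carbons: an aryne across C1'–C2', polarised by the ether on C6', can accept the C2' oxygen and the C7 acyl group from one and the same ring A carboxylate.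

## Logic of the disconnections

**25 ⇒ 24.** The cuts are the three phenolic O–CH2 bonds of the MOM ethers and the two C–OMe bonds of the C5 acetal; no skeletal bond is touched. The three phenols and the aldehyde of 25 would protonate the carbanion of the key step or add to the aryne, so they are masked by groups that fall in one mild acidic operation. The demand on the forward step is an acid weak and cold enough that the C2 hydroxyl does not add to the prenyl olefin.

**24 ⇒ 21 + 11 (through 22).** The cuts are C1'–C7 and C2'–O. An intermolecular attack on C7 would have to pass four ortho substituents; here an unhindered O–C bond is made first and the C–C bond follows intramolecularly. The gain is a split into two rings of similar size, with the C2' oxygen delivered by ring A, so that ring B needs only one protected oxygen. The forward step demands oxygen attack at the aryne carbon remote from the ether, and an acyl shift that outruns protonation; hence 21 must be free of O–H.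

**21 ⇒ 20 ⇒ 19.** The cuts are the ester O–CH2 bond (unmasking) and then C6–C7 (carbonylation retron). The free acid cannot be handled and hydrolysis of an ester flanked by two ortho groups is blocked, so the ester is chosen to cleave at silicon with fluoride. C7 is brought in as carbon monoxide on a C6–O triflate because C6 is meta to both ring oxygens and out of reach of electrophilic substitution or directed metalation. The gain is that C6 derives from a phenol oxygen of a phloroglucinol pattern. The demand is palladium insertion next to an acetal and a prenyl group, with alcoholysis faster than side reactions.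

**19 ⇒ 18 ⇒ 17.** The cuts are the acetal C–O bonds and the triflate S–O bond. The order matters: a hydrogen-bonded ortho-hydroxy aldehyde resists acetalisation, and an ortho-formyl ester would be diverted to a cyclic pseudo-ester, so the acetal is made after triflation and before carbonylation. The demand is an acid catalyst that spares the aryl MOM ethers.

**17 ⇒ 16 ⇒ 15 ⇒ 13 + 14.** The C1–CH2 bond of the prenyl group is cut by a Claisen retron, trading it for an O–C bond to the neighbouring oxygen; then follow the alkene-to-alkyne retron and the O–C(tertiary) bond. C1 must be distinguished from C3, the even more nucleophilic carbon between the two ethers, and a tether to the C6 oxygen leaves only C1 within reach. The demand is O-alkylation of a chelated phenoxide by a tertiary electrophile, then a [3,3] shift with allylic inversion.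

**13 ⇒ 12.** Two O–CH2 bonds are cut. 12 already holds all ring A oxygens and the formyl carbon, and its two ortho hydroxyls are equivalent, so no regiochemical question arises. The demand is to stop at the bis-ether, which the hydrogen bond of the last hydroxyl to the formyl group should ensure.

**11 ⇒ 10 ⇒ 9 ⇒ 5 (through 8, 7, 6).** The cuts are the triflate S–O bond, the carbamate C–O bond and the C1'–Si bond. Silicon must sit exactly between the two oxygens, which is the doubly activated site for directed ortho-metalation. The demand is lithiation that leaves the C–Cl bond alone and removal of the carbamate without acid.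

**5 ⇒ 4 ⇒ 2 ⇒ 1 (through 3).** The cuts are the carbamate O–C bond, the C2'–O bond (through C–B) and an O–CH2 bond. With chlorine and methyl already in 1, the missing oxygen is placed at the only ring hydrogen without an ortho neighbour. The gain is regiochemistry set by sterics and two oxygens differentiated from the start, with no statistical mono-protection. The demand is a C–H borylation that avoids the positions ortho to substituents.

## Other disconnections considered

**Alternative 1:** Ring A by Diels–Alder benzannulation.

- **Cut:** ring A bonds C1–C6 and C4–C5, so ring A is built onto a finished ring B ketone.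
- **Forward key step:** the triene 1-methoxy-7-methyl-1,3-bis(trimethylsilyloxy)octa-1,3,6-triene A2 and the aroyl ynal A3 combine in a thermal [4+2] cycloaddition; loss of methoxytrimethylsilane and desilylation should give A1.
- **In favour:** all six substituents of ring A are set in one operation and the ring A hydroxyls and aldehyde emerge unprotected, so only two MOM ethers remain. In protecting-group economy on ring A this is better than the chosen plan, and the overall step count should be equal or slightly lower.
- **Against:** the regiochemistry rests on the aldehyde of A3 outweighing the aroyl ketone as the polarising group, since the prenyl-bearing terminus of A2 must bond to the aroyl-bearing alkyne carbon. The substituted terminus of A2 lowers reactivity. The free aldehyde of A3 is open to Mukaiyama-type addition by the silyl ketene acetal. A3 is a doubly activated, sensitive alkyne whose preparation still requires the hindered C7–C1' bond, so the central problem is moved and not removed.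
- **Comparison:** the two plans face the same congested ketone. The alternative relies on a pericyclic step whose orientation is a competition between two acceptors, the chosen plan on an ionic step whose orientation is set by one substituent on the aryne. On regiochemical security the chosen plan is ahead; on step count the alternative is its equal or better.

**Alternative 2:** Ring B by Danheiser benzannulation.

- **Cut:** ring B bonds C6'–C1' and C2'–C3', with C5'–C6' closing by electrocyclisation.
- **Forward key step:** 4-chloro-3-methylcyclobut-2-en-1-one A5 opens on heating to a vinylketene, which takes up the ring A siloxyalkyne A6 by [2+2] addition, four-electron ring opening and six-electron ring closure to give the phenol A4.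
- **In favour:** chlorine, methyl and both oxygens of ring B are fixed by the connectivity of A5 and A6, and the two oxygens emerge differentiated (free hydroxyl and silyl ether). In regiocontrol of ring B it is the equal of the chosen plan, and it needs neither an aryne nor an organolithium on a chlorinated ring.
- **Against:** A4 is a diarylmethane, so C7 is at the wrong oxidation level. The later benzylic oxidation must act on a methylene flanked by four ortho substituents in the presence of the allylic prenyl hydrogens and two electron-rich rings. A5 is an allylic chloride in a strained enone and should be prone to loss of HCl, and A6 needs a multi-step homologation of a ring A benzylic unit.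
- **Comparison:** structurally it closes a ring where the chosen plan joins two. Mechanistically it is a thermal cascade with no regiochemical ambiguity, which is a point in its favour. In step economy it is worse, because oxidation, desilylation and a longer route to A6 are added.

**Alternative 3:** Carbon monoxide as linchpin.

- **Cut:** C6–C7 and C7–C1' at once.
- **Forward key step:** the ring A triflate 18, carbon monoxide and the ring B arylzinc chloride A8 couple under Pd(OAc)2 with a bulky phosphine (carbonylative Negishi coupling) to give the tetrakis(MOM) ether A7.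
- **In favour:** it is the most convergent plan and uses 18 of the present route directly. The aldehyde needs no acetal, steps 10 to 12 fall away, and A8 is two operations from 4 (MOM ether, then lithiation between the two oxygens and transmetalation with ZnCl2). In step economy it is clearly better, by about four steps.
- **Against:** transmetalation of a 2,6-dialkoxyarylzinc to an acylpalladium that itself has two ortho substituents, and reductive elimination to a ketone with four ortho groups, is the most demanding case for this coupling. Slow transmetalation leaves room for reduction, homocoupling or direct biaryl coupling, and the free aldehyde and the prenyl olefin sit next to the metal.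
- **Comparison:** the target and the hindrance are the same. The alternative forms C7–C1' by bimolecular organometallic steps at the most crowded centre, whereas the chosen plan forms it intramolecularly after an easy C–O bond formation; that is the advantage of the chosen plan. The regiochemistry on ring B is equally secure in both.

Key step: step 13

## Route

**Step 1**
Reactants: 1 2-chloro-3-methylphenol
Product: 2 2-chloro-1-(methoxymethoxy)-3-methylbenzene
Conditions: MOMCl, iPr2NEt, CH2Cl2, 0 °C to rt
Reagents that add atoms: chloromethyl methyl ether, COCCl
Why: Williamson-type O-alkylation of the phenoxide by an α-chloro ether; the MOM ether masks the future C6' oxygen, withstands base and organolithiums and later acts as a directing group.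

**Step 2**
Reactants: 2 2-chloro-1-(methoxymethoxy)-3-methylbenzene
Product: 4 4-chloro-3-(methoxymethoxy)-5-methylphenol, via aryl pinacol boronate 3 (not isolated)
Conditions: [Ir(OMe)(cod)]2 (cat.), 4,4'-di-tert-butyl-2,2'-bipyridine (cat.), B2pin2, THF, 80 °C; then aq. NaOH, H2O2, 0 °C to rt
Reagents that add atoms: bis(pinacolato)diboron, CC1(C)OB(OC1(C)C)B1OC(C)(C)C(C)(C)O1 (boron of 3 only); hydrogen peroxide, OO
Why: Sterically governed iridium-catalysed C–H borylation (Miyaura–Hartwig type) should attack the only ring hydrogen of 2 without an ortho neighbour, and oxidation of the C–B bond keeps the position. The new hydroxyl thus ends up para to chlorine and meta to the MOM ether without any electrophilic chlorination.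

**Step 3**
Reactants: 4 4-chloro-3-(methoxymethoxy)-5-methylphenol
Product: 5 4-chloro-3-(methoxymethoxy)-5-methylphenyl N-(propan-2-yl)carbamate
Conditions: iPrNCO, Et3N (cat.), CH2Cl2, rt
Reagents that add atoms: 2-isocyanatopropane, CC(C)N=C=O
Why: Amine-catalysed addition of the phenol to the isocyanate; the secondary carbamate is a strong ortho-directing group that can later be removed without acid or hydroxide.

**Step 4**
Reactants: 5 4-chloro-3-(methoxymethoxy)-5-methylphenyl N-(propan-2-yl)carbamate
Product: 9 4-chloro-3-(methoxymethoxy)-5-methyl-2-(trimethylsilyl)phenyl N-(propan-2-yl)carbamate, via N-silyl carbamate 6 (not isolated), via aryllithium 7 (not isolated), via N,C-disilyl carbamate 8 (not isolated)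
Conditions: TMSOTf, TMEDA, Et2O, 0 °C to rt; n-BuLi, TMEDA, −78 °C; TMSCl, −78 °C to rt; MeOH, aq. NaHCO3
Reagents that add atoms: trimethylsilyl trifluoromethanesulfonate, C[Si](C)(C)OS(=O)(=O)C(F)(F)F (N-silyl group of 6 to 8 only); n-butyllithium, [Li]CCCC (lithium of 7 only); chlorotrimethylsilane, C[Si](C)(C)Cl
Why: N-Silylation in the flask removes the N–H, and directed ortho-metalation should then occur at the one carbon flanked by both directing groups (carbamate and MOM ether), the future C1'. At −78 °C the aryl chloride should not exchange and the anionic Fries shift should stay slow; C-silylation and methanolysis of the N–Si bond give 9.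

**Step 5**
Reactants: 9 4-chloro-3-(methoxymethoxy)-5-methyl-2-(trimethylsilyl)phenyl N-(propan-2-yl)carbamate
Product: 11 4-chloro-3-(methoxymethoxy)-5-methyl-2-(trimethylsilyl)phenyl trifluoromethanesulfonate, via silylphenol 10 (not isolated)
Conditions: DBU, Et2NH, MeCN, 40 °C; then PhNTf2, rt
Reagents that add atoms: N-phenylbis(trifluoromethanesulfonimide), O=S(=O)(N(c1ccccc1)S(=O)(=O)C(F)(F)F)C(F)(F)F
Why: DBU removes the carbamate N–H and the phenoxide leaves in an E1cB fragmentation, diethylamine trapping the isocyanate as a urea. Triflation of the phenoxide in the same flask gives the ortho-silylaryl triflate without exposing the C–Si bond or the MOM ether to acid.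

**Step 6**
Reactants: 12 2,4,6-trihydroxybenzaldehyde
Product: 13 2-hydroxy-4,6-bis(methoxymethoxy)benzaldehyde
Conditions: MOMCl (2.1 equiv), iPr2NEt, CH2Cl2, 0 °C to rt
Reagents that add atoms: chloromethyl methyl ether, COCCl
Why: O-Alkylation of the para hydroxyl and one of the two equivalent ortho hydroxyls; the last hydroxyl is hydrogen-bonded to the formyl group and should be the least nucleophilic, so the reaction stops at the bis-ether with no regiochemical question.

**Step 7**
Reactants: 13 2-hydroxy-4,6-bis(methoxymethoxy)benzaldehyde; 14 3-chloro-3-methylbut-1-yne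
Product: 15 2,4-bis(methoxymethoxy)-6-[(2-methylbut-3-yn-2-yl)oxy]benzaldehyde
Conditions: DBU, CuCl2·2H2O (cat.), MeCN, 0 °C
Reagents that add atoms: none
Why: Copper-catalysed O-propargylation of a phenoxide by a tertiary propargylic chloride (through a copper acetylide-derived electrophile). Attaching the five-carbon unit to this oxygen fixes in advance the ring carbon to which it will be delivered.

**Step 8**
Reactants: 15 2,4-bis(methoxymethoxy)-6-[(2-methylbut-3-yn-2-yl)oxy]benzaldehyde
Product: 17 2-hydroxy-4,6-bis(methoxymethoxy)-3-(3-methylbut-2-en-1-yl)benzaldehyde, via dimethylallyl aryl ether 16 (not isolated)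
Conditions: H2 (1 atm), Pd/CaCO3 poisoned with Pb(OAc)2 (Lindlar catalyst), quinoline, toluene, rt; filter; 110 °C
Reagents that add atoms: none
Why: Semi-hydrogenation of the terminal alkyne gives the 1,1-dimethylallyl ether 16, which on heating should undergo an aromatic Claisen [3,3] rearrangement to the only free ortho carbon. Allylic inversion turns the tertiary ether into the linear prenyl group at C1 and tautomerisation restores the phenol.

**Step 9**
Reactants: 17 2-hydroxy-4,6-bis(methoxymethoxy)-3-(3-methylbut-2-en-1-yl)benzaldehyde
Product: 18 2-formyl-3,5-bis(methoxymethoxy)-6-(3-methylbut-2-en-1-yl)phenyl trifluoromethanesulfonate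
Conditions: NaH, PhNTf2, THF, 0 °C to rt
Reagents that add atoms: N-phenylbis(trifluoromethanesulfonimide), O=S(=O)(N(c1ccccc1)S(=O)(=O)C(F)(F)F)C(F)(F)F
Why: Sulfonylation of the sodium phenoxide by a mild triflyl donor turns the C6 oxygen into a leaving group for palladium; the basic conditions leave the MOM ethers and the prenyl group alone.

**Step 10**
Reactants: 18 2-formyl-3,5-bis(methoxymethoxy)-6-(3-methylbut-2-en-1-yl)phenyl trifluoromethanesulfonate
Product: 19 2-(dimethoxymethyl)-3,5-bis(methoxymethoxy)-6-(3-methylbut-2-en-1-yl)phenyl trifluoromethanesulfonate
Conditions: HC(OMe)3, MeOH, PPTS (cat.), rt; Et3N quench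
Reagents that add atoms: trimethyl orthoformate, COC(OC)OC; methanol, CO
Why: Acid-catalysed acetalisation driven by the orthoformate as water scavenger. It is placed here because the chelated hydroxy aldehyde 17 would resist it and an ortho-formyl ester would be diverted to a cyclic pseudo-ester; a pyridinium salt at rt should spare the aryl MOM ethers.

**Step 11**
Reactants: 19 2-(dimethoxymethyl)-3,5-bis(methoxymethoxy)-6-(3-methylbut-2-en-1-yl)phenyl trifluoromethanesulfonate
Product: 20 2-(trimethylsilyl)ethyl 2-(dimethoxymethyl)-3,5-bis(methoxymethoxy)-6-(3-methylbut-2-en-1-yl)benzoate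
Conditions: Pd(OAc)2 (cat.), Fe(C5H4PPh2)2 (dppf, cat.), Et3N, Me3SiCH2CH2OH (5 equiv), CO (3 bar), DMF, 80 °C
Reagents that add atoms: carbon monoxide, [C-]#[O+]; 2-(trimethylsilyl)ethanol, C[Si](C)(C)CCO
Why: Palladium-catalysed alkoxycarbonylation of an aryl triflate: oxidative addition to zerovalent palladium formed in the flask, CO insertion and alcoholysis of the acylpalladium form the C6–C7 bond. The silylethyl ester is chosen because it can later be cleaved at silicon, away from the shielded carbonyl.

**Step 12**
Reactants: 20 2-(trimethylsilyl)ethyl 2-(dimethoxymethyl)-3,5-bis(methoxymethoxy)-6-(3-methylbut-2-en-1-yl)benzoate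
Product: 21 caesium 2-(dimethoxymethyl)-3,5-bis(methoxymethoxy)-6-(3-methylbut-2-en-1-yl)benzoate
Conditions: CsF (2 equiv), DMF, 60 °C; evaporate, co-evaporate with toluene, dry in vacuo
Reagents that add atoms: caesium fluoride, [Cs+].[F-]
Why: Fluoride attacks silicon and β-elimination releases ethene and the carboxylate, a known fluoride-induced fragmentation of 2-silylethyl esters. The co-products are gases, so the dry caesium salt is obtained without any acidic work-up.

**Step 13**
Reactants: 21 caesium 2-(dimethoxymethyl)-3,5-bis(methoxymethoxy)-6-(3-methylbut-2-en-1-yl)benzoate; 11 4-chloro-3-(methoxymethoxy)-5-methyl-2-(trimethylsilyl)phenyl trifluoromethanesulfonate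
Product: 24 [3-chloro-6-hydroxy-2-(methoxymethoxy)-4-methylphenyl][2-(dimethoxymethyl)-3,5-bis(methoxymethoxy)-6-(3-methylbut-2-en-1-yl)phenyl]methanone, via aryne 22 (not isolated), via aryl caesium ester 23 (not isolated)
Conditions: CsF (3 equiv), 18-crown-6 (0.3 equiv), THF, 80 °C (sealed tube), slow addition of 11 (1.2 equiv); cold sat. aq. NH4Cl
Reagents that add atoms: none
Why: Fluoride attacks the silicon of 11 and triflate leaves from the neighbouring carbon, giving aryne 22 across C1'–C2'. The carboxylate oxygen of 21 should add to C2', the aryne carbon remote from the MOM ether, because the inductively withdrawing C6' oxygen (buttressed by the C5' chlorine) makes C2' the more electrophilic terminus and lets the negative charge develop at C1' beside that oxygen. The aryl caesium 23 then attacks the carbonyl of its own aryl ester (4-exo-trig) to a four-membered tetrahedral alkoxide, whose ring C–O bond breaks to release the C2' phenoxide, so that the aryne is inserted into the acyl–oxygen bond and C2'–O and C1'–C7 are formed. The closest known reaction type is the fluoride-induced insertion of arynes into the C–O bond of carboxylic acids to give ortho-hydroxyaryl ketones, mechanistically an intramolecular anionic Fries-type acyl shift. No ring is retained, since the four-membered ring is only a transient intermediate, and no stereocentre is created. Two selectivities are needed: the regiochemistry, secured by the C6' ether as explained, and acyl shift in preference to protonation of 23, secured by the pre-formed salt 21 (no O–H), an aprotic solvent without acidic C–H bonds and heat. The acyl shift must reach a carbonyl flanked by the C1 prenyl and C5 acetal groups, but it is intramolecular, whereas any intermolecular approach to this ketone would be more hindered still. Slow addition of 11 keeps the aryne concentration low, so that the product phenoxide, deactivated by conjugation with the new ketone, should not be arylated further.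

**Step 14**
Reactants: 24 [3-chloro-6-hydroxy-2-(methoxymethoxy)-4-methylphenyl][2-(dimethoxymethyl)-3,5-bis(methoxymethoxy)-6-(3-methylbut-2-en-1-yl)phenyl]methanone
Product: 25 pestalone E, 2-(3-chloro-2,6-dihydroxy-4-methylbenzoyl)-4,6-dihydroxy-3-(3-methylbut-2-en-1-yl)benzaldehyde
Conditions: aq. HCl (3 M), MeOH, 0 °C to rt
Reagents that add atoms: water, O
Why: Acid-catalysed hydrolysis of the dimethyl acetal and acetal exchange of the three aryl MOM ethers with methanol (global deprotection). The electron-rich acetal and the MOM ethers beside carbonyl groups should cleave at rt, where addition of the C2 hydroxyl to the prenyl olefin is slow.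

## Compound list

1 | 2-chloro-3-methylphenol | Cc1cccc(O)c1Cl | starting material
2 | 2-chloro-1-(methoxymethoxy)-3-methylbenzene | COCOc1cccc(C)c1Cl | intermediate
3 | 2-[4-chloro-3-(methoxymethoxy)-5-methylphenyl]-4,4,5,5-tetramethyl-1,3,2-dioxaborolane | COCOc1cc(B2OC(C)(C)C(C)(C)O2)cc(C)c1Cl | intermediate (not isolated)
4 | 4-chloro-3-(methoxymethoxy)-5-methylphenol | COCOc1cc(O)cc(C)c1Cl | intermediate
5 | 4-chloro-3-(methoxymethoxy)-5-methylphenyl N-(propan-2-yl)carbamate | COCOc1cc(OC(=O)NC(C)C)cc(C)c1Cl | intermediate
6 | 4-chloro-3-(methoxymethoxy)-5-methylphenyl N-(propan-2-yl)-N-(trimethylsilyl)carbamate | COCOc1cc(OC(=O)N(C(C)C)[Si](C)(C)C)cc(C)c1Cl | intermediate (not isolated)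
7 | {3-chloro-2-(methoxymethoxy)-4-methyl-6-[(propan-2-yl)(trimethylsilyl)carbamoyloxy]phenyl}lithium | COCOc1c([Li])c(OC(=O)N(C(C)C)[Si](C)(C)C)cc(C)c1Cl | intermediate (not isolated)
8 | 4-chloro-3-(methoxymethoxy)-5-methyl-2-(trimethylsilyl)phenyl N-(propan-2-yl)-N-(trimethylsilyl)carbamate | COCOc1c([Si](C)(C)C)c(OC(=O)N(C(C)C)[Si](C)(C)C)cc(C)c1Cl | intermediate (not isolated)
9 | 4-chloro-3-(methoxymethoxy)-5-methyl-2-(trimethylsilyl)phenyl N-(propan-2-yl)carbamate | COCOc1c([Si](C)(C)C)c(OC(=O)NC(C)C)cc(C)c1Cl | intermediate
10 | 4-chloro-3-(methoxymethoxy)-5-methyl-2-(trimethylsilyl)phenol (present as its DBU salt) | COCOc1c([Si](C)(C)C)c(O)cc(C)c1Cl | intermediate (not isolated)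
11 | 4-chloro-3-(methoxymethoxy)-5-methyl-2-(trimethylsilyl)phenyl trifluoromethanesulfonate | Cc1cc(OS(=O)(=O)C(F)(F)F)c([Si](C)(C)C)c(OCOC)c1Cl | intermediate
12 | 2,4,6-trihydroxybenzaldehyde | O=Cc1c(O)cc(O)cc1O | starting material
13 | 2-hydroxy-4,6-bis(methoxymethoxy)benzaldehyde | COCOc1cc(O)c(C=O)c(OCOC)c1 | intermediate
14 | 3-chloro-3-methylbut-1-yne | C#CC(C)(C)Cl | starting material
15 | 2,4-bis(methoxymethoxy)-6-[(2-methylbut-3-yn-2-yl)oxy]benzaldehyde | COCOc1cc(OCOC)c(C=O)c(OC(C)(C)C#C)c1 | intermediate
16 | 2,4-bis(methoxymethoxy)-6-[(2-methylbut-3-en-2-yl)oxy]benzaldehyde | COCOc1cc(OCOC)c(C=O)c(OC(C)(C)C=C)c1 | intermediate (not isolated)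
17 | 2-hydroxy-4,6-bis(methoxymethoxy)-3-(3-methylbut-2-en-1-yl)benzaldehyde | COCOc1cc(OCOC)c(C=O)c(O)c1CC=C(C)C | intermediate
18 | 2-formyl-3,5-bis(methoxymethoxy)-6-(3-methylbut-2-en-1-yl)phenyl trifluoromethanesulfonate | COCOc1cc(OCOC)c(C=O)c(OS(=O)(=O)C(F)(F)F)c1CC=C(C)C | intermediate
19 | 2-(dimethoxymethyl)-3,5-bis(methoxymethoxy)-6-(3-methylbut-2-en-1-yl)phenyl trifluoromethanesulfonate | COCOc1cc(OCOC)c(C(OC)OC)c(OS(=O)(=O)C(F)(F)F)c1CC=C(C)C | intermediate
20 | 2-(trimethylsilyl)ethyl 2-(dimethoxymethyl)-3,5-bis(methoxymethoxy)-6-(3-methylbut-2-en-1-yl)benzoate | COCOc1cc(OCOC)c(C(OC)OC)c(C(=O)OCC[Si](C)(C)C)c1CC=C(C)C | intermediate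
21 | caesium 2-(dimethoxymethyl)-3,5-bis(methoxymethoxy)-6-(3-methylbut-2-en-1-yl)benzoate | COCOc1cc(OCOC)c(C(OC)OC)c(C(=O)[O-])c1CC=C(C)C.[Cs+] | intermediate
22 | 4-chloro-3-(methoxymethoxy)-5-methyl-1,2-didehydrobenzene | CC1=CC#CC(OCOC)=C1Cl | intermediate (not isolated)
23 | caesium 3-chloro-6-{[2-(dimethoxymethyl)-3,5-bis(methoxymethoxy)-6-(3-methylbut-2-en-1-yl)benzoyl]oxy}-2-(methoxymethoxy)-4-methylbenzen-1-ide | CC(C)=CCc1c(OCOC)cc(OCOC)c(C(OC)OC)c1C(=O)Oc1cc(C)c(Cl)c(OCOC)[c-]1.[Cs+] | intermediate (not isolated)
24 | [3-chloro-6-hydroxy-2-(methoxymethoxy)-4-methylphenyl][2-(dimethoxymethyl)-3,5-bis(methoxymethoxy)-6-(3-methylbut-2-en-1-yl)phenyl]methanone | CC(C)=CCc1c(OCOC)cc(OCOC)c(C(OC)OC)c1C(=O)c1c(O)cc(C)c(Cl)c1OCOC | intermediate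
25 | pestalone E, 2-(3-chloro-2,6-dihydroxy-4-methylbenzoyl)-4,6-dihydroxy-3-(3-methylbut-2-en-1-yl)benzaldehyde | CC(C)=CCc1c(O)cc(O)c(C=O)c1C(=O)c1c(O)cc(C)c(Cl)c1O | target

## Step count and least certain steps

Total: 14 steps (steps 1 to 5 to the aryne precursor 11, steps 6 to 12 to the salt 21, the key step 13 and the deprotection 14). The longest linear sequence is 9 steps, from 12 to 25 through steps 6 to 14.

**Step 13 (key step).** The most likely failure is protonation of the C1' carbanion by adventitious water or solvent before the four-centre acyl shift onto the doubly ortho-substituted carbonyl. A second is arylation of the product phenoxide by further aryne. The fallback sets out from 19 and 4 and returns at 24; it replaces the aryne by carbonylative esterification and a base-induced acyl shift. Palladium-catalysed aryloxycarbonylation of 19 with the phenol 4 (Pd(OAc)2, Fe(C5H4PPh2)2, Et3N, CO, DMF, 80 °C) should give the aryl ester 4-chloro-3-(methoxymethoxy)-5-methylphenyl 2-(dimethoxymethyl)-3,5-bis(methoxymethoxy)-6-(3-methylbut-2-en-1-yl)benzoate F1. Lithium 2,2,6,6-tetramethylpiperidide (2.5 equiv, THF, −78 to 0 °C) should then lithiate C1' between the ester oxygen and the MOM ether. In a strictly aprotic medium the persistent lithio species has no outlet other than the anionic ortho-Fries shift, which gives 24 on work-up. The excess of base allows for reversible, harmless lithiation of ring A at C3.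

**Step 11.** Turnover may be slow at a triflate flanked by two ortho groups when the alcohol is not the solvent. That would leave time for reduction of the arylpalladium or for interception of the acylpalladium by the neighbouring prenyl olefin. The fallback sets out from 13 and returns at 20; it carbonylates before the prenyl group is on the ring. Triflation of 13 (NaH, PhNTf2, THF) should give 2-formyl-3,5-bis(methoxymethoxy)phenyl trifluoromethanesulfonate F2. Acetalisation (HC(OMe)3, MeOH, PPTS) gives 2-(dimethoxymethyl)-3,5-bis(methoxymethoxy)phenyl trifluoromethanesulfonate F3, and carbonylation as in step 11 gives 2-(trimethylsilyl)ethyl 2-(dimethoxymethyl)-3,5-bis(methoxymethoxy)benzoate F4. Bromination para to the C3 ether (NBS, NaHCO3, MeCN, 0 °C) should give 2-(trimethylsilyl)ethyl 2-bromo-6-(dimethoxymethyl)-3,5-bis(methoxymethoxy)benzoate F5. Stille coupling with tributyl(3-methylbut-2-en-1-yl)stannane (Pd(PPh3)4, DMF, 90 °C) then gives 20.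

**Step 14.** Acid may add the C2 hydroxyl across the prenyl olefin (chroman formation), and methoxymethyl cations may be captured by the freed electron-rich rings before all three ethers are gone. The fallback sets out from 24 and returns at 25; it avoids strong Brønsted acid. Mild transacetalisation (PPTS, acetone/H2O, rt) should free only the aldehyde, giving 2-[3-chloro-6-hydroxy-2-(methoxymethoxy)-4-methylbenzoyl]-4,6-bis(methoxymethoxy)-3-(3-methylbut-2-en-1-yl)benzaldehyde F6. Trimethylsilyl triflate with 2,2'-bipyridyl (CH2Cl2, 0 °C) should then convert the aryl MOM ethers and the free phenol into silyl ethers, giving 2-{3-chloro-4-methyl-2,6-bis[(trimethylsilyl)oxy]benzoyl}-3-(3-methylbut-2-en-1-yl)-4,6-bis[(trimethylsilyl)oxy]benzaldehyde F7, which water hydrolyses to 25 on work-up.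

**Step 7.** The phenoxide of 13 is chelated to the ortho formyl group and weakly nucleophilic, so loss of HCl from the tertiary propargylic chloride may outrun O-alkylation. The fallback sets out from 13 and returns at 16, at the thermal stage of step 8. The carbonate tert-butyl 2-methylbut-3-en-2-yl carbonate F8 is made from 2-methylbut-3-en-2-ol, n-BuLi and di-tert-butyl dicarbonate. Palladium-catalysed O-allylation of 13 with it (Pd(PPh3)4, THF, 0 °C; Tsuji–Trost type) should, under kinetic control, attack the more substituted terminus of the allylpalladium intermediate and give 16 directly, without a hydrogenation.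

## Further compounds

F1 | step 13 | 4-chloro-3-(methoxymethoxy)-5-methylphenyl 2-(dimethoxymethyl)-3,5-bis(methoxymethoxy)-6-(3-methylbut-2-en-1-yl)benzoate | CC(C)=CCc1c(OCOC)cc(OCOC)c(C(OC)OC)c1C(=O)Oc1cc(C)c(Cl)c(OCOC)c1
F2 | step 11 | 2-formyl-3,5-bis(methoxymethoxy)phenyl trifluoromethanesulfonate | COCOc1cc(OCOC)c(C=O)c(OS(=O)(=O)C(F)(F)F)c1
F3 | step 11 | 2-(dimethoxymethyl)-3,5-bis(methoxymethoxy)phenyl trifluoromethanesulfonate | COCOc1cc(OCOC)c(C(OC)OC)c(OS(=O)(=O)C(F)(F)F)c1
F4 | step 11 | 2-(trimethylsilyl)ethyl 2-(dimethoxymethyl)-3,5-bis(methoxymethoxy)benzoate | COCOc1cc(OCOC)c(C(OC)OC)c(C(=O)OCC[Si](C)(C)C)c1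
F5 | step 11 | 2-(trimethylsilyl)ethyl 2-bromo-6-(dimethoxymethyl)-3,5-bis(methoxymethoxy)benzoate | COCOc1cc(OCOC)c(C(OC)OC)c(C(=O)OCC[Si](C)(C)C)c1Br
F6 | step 14 | 2-[3-chloro-6-hydroxy-2-(methoxymethoxy)-4-methylbenzoyl]-4,6-bis(methoxymethoxy)-3-(3-methylbut-2-en-1-yl)benzaldehyde | CC(C)=CCc1c(OCOC)cc(OCOC)c(C=O)c1C(=O)c1c(O)cc(C)c(Cl)c1OCOC
F7 | step 14 | 2-{3-chloro-4-methyl-2,6-bis[(trimethylsilyl)oxy]benzoyl}-3-(3-methylbut-2-en-1-yl)-4,6-bis[(trimethylsilyl)oxy]benzaldehyde | CC(C)=CCc1c(O[Si](C)(C)C)cc(O[Si](C)(C)C)c(C=O)c1C(=O)c1c(O[Si](C)(C)C)cc(C)c(Cl)c1O[Si](C)(C)C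
F8 | step 7 | tert-butyl 2-methylbut-3-en-2-yl carbonate | C=CC(C)(C)OC(=O)OC(C)(C)C
A1 | alternative 1 | 2-[3-chloro-2,6-bis(methoxymethoxy)-4-methylbenzoyl]-4,6-dihydroxy-3-(3-methylbut-2-en-1-yl)benzaldehyde | CC(C)=CCc1c(O)cc(O)c(C=O)c1C(=O)c1c(OCOC)cc(C)c(Cl)c1OCOC
A2 | alternative 1 | 1-methoxy-7-methyl-1,3-bis(trimethylsilyloxy)octa-1,3,6-triene | COC(O[Si](C)(C)C)=CC(O[Si](C)(C)C)=CCC=C(C)C
A3 | alternative 1 | 4-[3-chloro-2,6-bis(methoxymethoxy)-4-methylphenyl]-4-oxobut-2-ynal | O=CC#CC(=O)c1c(OCOC)cc(C)c(Cl)c1OCOC
A4 | alternative 2 | 6-chloro-2-{[2-(dimethoxymethyl)-3,5-bis(methoxymethoxy)-6-(3-methylbut-2-en-1-yl)phenyl]methyl}-5-methyl-3-[tri(propan-2-yl)silyloxy]phenol | Cc1cc(O[Si](C(C)C)(C(C)C)C(C)C)c(Cc2c(CC=C(C)C)c(OCOC)cc(OCOC)c2C(OC)OC)c(O)c1Cl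
A5 | alternative 2 | 4-chloro-3-methylcyclobut-2-en-1-one | CC1=CC(=O)C1Cl
A6 | alternative 2 | ({3-[2-(dimethoxymethyl)-3,5-bis(methoxymethoxy)-6-(3-methylbut-2-en-1-yl)phenyl]prop-1-yn-1-yl}oxy)tri(propan-2-yl)silane | CC(C)=CCc1c(OCOC)cc(OCOC)c(C(OC)OC)c1CC#CO[Si](C(C)C)(C(C)C)C(C)C
A7 | alternative 3 | 2-[3-chloro-2,6-bis(methoxymethoxy)-4-methylbenzoyl]-4,6-bis(methoxymethoxy)-3-(3-methylbut-2-en-1-yl)benzaldehyde | CC(C)=CCc1c(OCOC)cc(OCOC)c(C=O)c1C(=O)c1c(OCOC)cc(C)c(Cl)c1OCOC
A8 | alternative 3 | [3-chloro-2,6-bis(methoxymethoxy)-4-methylphenyl]zinc chloride | COCOc1cc(C)c(Cl)c(OCOC)c1[Zn]Cl
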